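The target is an ether of two flavan-3,4-diols that share the 3R,4R cis-diol and differ only at C2: half A is all-cis (2R,3R,4R), half B is 2S. Everything rests on cutting ring C of half A between O1 and C2 and between C4a and C4. Because O1 and C4a are ortho neighbours on the pyrogallol-type ring A and C2–C3–C4 is an all-cis triad, the key step joins a 2,3-diallyl pyrogallol titanium phenoxide with a catalyst-made cis-epoxy aldehyde (C4 = CHO): ortho C-attack on the aldehyde, then strain-releasing 6-endo oxirane opening by the phenol oxygen, setting C2 and C4 from C3. The trans-epoxide gives half B; a boron-guided epoxide opening forms the ether.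

Key step: step 8

Remark on the chemistry: flavan numbering (O1, C2, C3, C4, C4a to C8a; ring A = benzo ring, ring C = pyran ring) is used for both halves; half A = (2R,3R,4R), half B = (2S,3R,4R), and the target carries both C4–O bonds cis to the neighbouring 3-OH.

Step 1
Reactants: 1 4-hydroxybenzaldehyde
Product: 2 4-formylphenyl pivalate
Conditions: pivaloyl chloride, Et3N, DMAP (cat.), CH2Cl2, 0 °C to rt
Reagents that add atoms: pivaloyl chloride CC(C)(C)C(Cl)=O
Why: Simple O-acylation of the phenol; the pivalate later keeps the 4-oxyphenyl ring electron-poor so that the benzylic oxirane carbon reacts by SN2 and not by ionisation.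

Step 2
Reactants: 2 4-formylphenyl pivalate
Product: 3 ethyl (Z)-3-[4-(pivaloyloxy)phenyl]prop-2-enoate
Conditions: (PhO)2P(O)CH2CO2Et, NaH, THF, −78 to 0 °C
Reagents that add atoms: ethyl 2-(diphenoxyphosphoryl)acetate CCOC(=O)CP(=O)(Oc1ccccc1)Oc1ccccc1
Why: Ando variant of the Horner–Wadsworth–Emmons olefination, in which the diaryl phosphonate eliminates rapidly from the kinetic adduct and should give the (Z)-cinnamate needed for a cis-oxirane.

Step 3
Reactants: 3 ethyl (Z)-3-[4-(pivaloyloxy)phenyl]prop-2-enoate
Product: 4 ethyl (2S,3S)-3-[4-(pivaloyloxy)phenyl]oxirane-2-carboxylate (cis)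
Conditions: (S,S)-N,N'-bis(3,5-di-tert-butylsalicylidene)-1,2-cyclohexanediaminomanganese chloride (5 mol%), 4-phenylpyridine N-oxide, NaOCl (aq., pH 11.3), CH2Cl2, 4 °C
Reagents that add atoms: sodium hypochlorite [Na+].[O-]Cl
Why: Jacobsen–Katsuki epoxidation of a cis-cinnamate ester, a privileged substrate class; both oxirane stereocentres are set by the catalyst (the antipode of the one that gives the (2R,3R)-glycidate from ethyl cis-cinnamate), and minor trans-epoxide is removed by chromatography.

Step 4
Reactants: 4 ethyl (2S,3S)-3-[4-(pivaloyloxy)phenyl]oxirane-2-carboxylate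
Product: 5 [(2R,3S)-3-[4-(pivaloyloxy)phenyl]oxiran-2-yl]methanol (cis)
Conditions: NaBH4, EtOH, 0 °C
Reagents that add atoms: none
Why: Borohydride reduction of an α-oxygen-activated glycidic ester, which should leave the hindered aryl pivalate and the oxirane untouched.

Step 5
Reactants: 5 [(2R,3S)-3-[4-(pivaloyloxy)phenyl]oxiran-2-yl]methanol
Product: 6 (2S,3S)-3-[4-(pivaloyloxy)phenyl]oxirane-2-carbaldehyde (cis)
Conditions: Dess–Martin periodinane, CH2Cl2, 0 °C to rt
Reagents that add atoms: none
Why: Dess–Martin oxidation of the primary alcohol under non-basic conditions that should not epimerise or open the oxirane; the aldehyde is used without storage.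

Step 6
Reactants: 7 2,3-dihydroxybenzaldehyde
Product: 8 2,3-bis(allyloxy)benzaldehyde
Conditions: allyl bromide, K2CO3, DMF, 60 °C
Reagents that add atoms: allyl bromide C=CCBr
Why: Williamson etherification of both phenols; allyl ethers cannot migrate to the neighbouring phenoxide in the key step and are removed at the end under zerovalent palladium catalysis.

Step 7
Reactants: 8 2,3-bis(allyloxy)benzaldehyde
Product: 10 2,3-bis(allyloxy)phenol, via 2,3-bis(allyloxy)phenyl formate 9 (not isolated)
Conditions: mCPBA, CH2Cl2, 0 °C to rt; then K2CO3 (cat.), MeOH, rt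
Reagents that add atoms: 3-chloroperbenzoic acid OOC(=O)c1cccc(Cl)c1
Why: Baeyer–Villiger (Dakin-type) oxidation in which the electron-rich aryl group migrates; the formate is methanolysed in the same flask, and the allyl alkenes are deactivated toward the peracid.

Step 8
Reactants: 10 2,3-bis(allyloxy)phenol; 6 (2S,3S)-3-[4-(pivaloyloxy)phenyl]oxirane-2-carbaldehyde
Product: 12 4-[(2R,3R,4R)-7,8-bis(allyloxy)-3,4-dihydroxychroman-2-yl]phenyl pivalate (diol A), via epoxy diol 11 (not isolated)
Conditions: 10, Ti(OiPr)4 (1.0 equiv), toluene, rt, iPrOH removed in vacuo; then 6, toluene, −20 °C to rt; then 45 °C; aq. Rochelle salt work-up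
Reagents that add atoms: none
Why: Proposed new method: the aryloxytitanium triisopropoxide ArOTi(OiPr)3 binds the aldehyde of 6 and delivers the only free ortho carbon of the phenoxide (the future C4a) to the carbonyl carbon through a six-membered cyclic transition state, and the titanium-bound 2,3-epoxy alkoxide 11 is then opened at its benzylic, carbinol-distal carbon by the phenol oxygen. The closest known reaction types are the ortho-specific hydroxyalkylation of metal phenoxides with chiral α-oxy aldehydes, the Ti(OiPr)4-mediated C3-selective opening of 2,3-epoxy alcohols and the phenol–oxirane closure of aryl epoxides to flavan-3-ols. Ring C closes in the 6-endo-tet mode with release of the oxirane strain, and the 5-exo alternative at C3 is disfavoured because C3 is not benzylic and is deactivated by the adjacent C4–O bond. C4 is set in the addition of the non-chelating titanium reagent under Felkin–Anh/Cornforth control by the oxirane oxygen on C3 (anti adduct, hence 3,4-cis), C2 is set by stereospecific SN2 inversion of the cis-oxirane carbon (hence 2,3-cis), and C3 is carried over from the catalyst-made glycidate. Ortho-regioselectivity is secured because the other ortho position of 10 bears an allyloxy group, and stereospecificity at C2 is secured by the electron-poor 4-pivaloyloxyphenyl group, which should suppress ionisation to a benzylic cation.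

Step 9
Reactants: 2 4-formylphenyl pivalate
Product: 13 4-[(E)-3-oxoprop-1-en-1-yl]phenyl pivalate
Conditions: Ph3P=CHCHO, toluene, 80 °C
Reagents that add atoms: (triphenylphosphoranylidene)acetaldehyde O=CC=P(c1ccccc1)(c1ccccc1)c1ccccc1
Why: Wittig olefination with the stabilised formylmethylene ylide, which should give the (E)-enal.

Step 10
Reactants: 13 4-[(E)-3-oxoprop-1-en-1-yl]phenyl pivalate
Product: 14 (2S,3R)-3-[4-(pivaloyloxy)phenyl]oxirane-2-carbaldehyde (trans)
Conditions: H2O2 (35% aq.), (S)-2-[bis(3,5-bis(trifluoromethyl)phenyl)(trimethylsilyloxy)methyl]pyrrolidine (10 mol%), CH2Cl2, rt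
Reagents that add atoms: hydrogen peroxide OO
Why: Organocatalytic iminium–enamine epoxidation of an enal with a Jørgensen–Hayashi catalyst (the antipode of the one that gives (2R,3S)-epoxycinnamaldehyde), in which the shielded iminium ion takes up H2O2 on one face and the enamine closes the trans-oxirane, so both stereocentres are set by the catalyst.

Step 11
Reactants: 10 2,3-bis(allyloxy)phenol; 14 (2S,3R)-3-[4-(pivaloyloxy)phenyl]oxirane-2-carbaldehyde
Product: 16 4-[(2S,3R,4R)-7,8-bis(allyloxy)-3,4-dihydroxychroman-2-yl]phenyl pivalate (diol B), via epoxy diol 15 (not isolated)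
Conditions: 10, Ti(OiPr)4 (1.0 equiv), toluene, rt, iPrOH removed in vacuo; then 14, toluene, −20 °C to rt; then 45 °C; aq. Rochelle salt work-up
Reagents that add atoms: none
Why: Proposed new method: the same titanium phenoxide ortho-hydroxyalkylation and 6-endo oxirane-opening annulation as in step 8 (closest known reaction types: ortho-specific hydroxyalkylation of metal phenoxides with α-oxy aldehydes and the phenol–oxirane closure of trans-aryl epoxides to 2,3-trans-flavan-3-ols), in which Felkin–Anh/Cornforth addition should set C4 cis to O3 and SN2 inversion of the trans-oxirane carbon should set C2 trans to O3.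

Step 12
Reactants: 16 4-[(2S,3R,4R)-7,8-bis(allyloxy)-3,4-dihydroxychroman-2-yl]phenyl pivalate
Product: 17 3,4-O-thiocarbonyl derivative (cyclic thionocarbonate) of 16
Conditions: 1,1'-thiocarbonyldiimidazole, DMAP (cat.), THF, rt to 40 °C
Reagents that add atoms: 1,1'-thiocarbonyldiimidazole S=C(n1ccnc1)n1ccnc1
Why: First stage of the Corey–Winter olefination; the cis-3,4-diol should close readily to the five-membered cyclic thionocarbonate.

Step 13
Reactants: 17 cyclic thionocarbonate of 16
Product: 18 4-[(R)-7,8-bis(allyloxy)-2H-chromen-2-yl]phenyl pivalate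
Conditions: 1,3-dimethyl-2-phenyl-1,3,2-diazaphospholidine, THF, 40 °C
Reagents that add atoms: none
Why: Corey–Winter olefination with the Corey–Hopkins reagent, in which sulfur abstraction and stereospecific cycloreversion with loss of CO2 should give the flav-3-ene near room temperature; C2 is untouched (its descriptor changes only through the priority rules) and thermal ring-opening of the chromene is avoided.

Step 14
Reactants: 18 4-[(R)-7,8-bis(allyloxy)-2H-chromen-2-yl]phenyl pivalate; 12 diol A
Product: 22 hexa-O-allyl di-O-pivaloyl ether dimer (C4–O–C4 linked; half A 2R,3R,4R; half B 2S,3R,4R), via flavene oxide 19 (not isolated), via cis-diol boronate 20 (not isolated), via bridged boronate 21 (not isolated)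
Conditions: 18, dimethyldioxirane (acetone solution, 1.1 equiv), CH2Cl2, −40 °C, volatiles removed cold; separately 12, 4-nitrophenylboronic acid (1.0 equiv), 4 Å MS, MeCN, rt; both combined in MeCN, −40 to 0 °C; aq. NaHCO3 work-up
Reagents that add atoms: dimethyldioxirane CC1(C)OO1
Why: Proposed new method: dimethyldioxirane should epoxidise C3=C4 of 18 anti to the C2 aryl group, the Lewis acidic boron of boronate 20 then binds the oxirane oxygen of 19, the C4–O bond ionises to a benzylic cation stabilised by O1 and the 7-allyloxy group, and the resulting borate hands the pseudo-equatorial O4 of half A to C4 on the face of the departing oxygen (SNi), that is cis to the new 3-OH of half B, the closest known reaction type being boronic-ester-mediated 1,2-cis glycosylation of diol acceptors with 1,2-anhydro sugars (boron-mediated aglycon delivery).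

Step 15
Reactants: 22 hexa-O-allyl di-O-pivaloyl ether dimer
Product: 23 (2R,3R,4R)-2-(4-hydroxyphenyl)-4-{[(2S,3R,4R)-3,7,8-trihydroxy-2-(4-hydroxyphenyl)chroman-4-yl]oxy}chromane-3,7,8-triol (CNP0241481.1)
Conditions: Pd(PPh3)4 (10 mol%), K2CO3, degassed MeOH–THF, rt, argon; pH 6–7 phosphate buffer quench
Reagents that add atoms: none
Why: Tsuji–Trost-type deallylation in which zerovalent palladium ionises the six aryl allyl ethers to π-allyl complexes that methoxide captures, while carbonate-mediated methanolysis removes the two aryl pivalates; no acid and no hydrogenolysis touch the bis-benzylic ether or the benzylic stereocentres.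

Compound list
1 | 4-hydroxybenzaldehyde | O=Cc1ccc(O)cc1 | starting material
2 | 4-formylphenyl pivalate | CC(C)(C)C(=O)Oc1ccc(C=O)cc1 | intermediate
3 | ethyl (Z)-3-[4-(pivaloyloxy)phenyl]prop-2-enoate | CCOC(=O)/C=C\c1ccc(OC(=O)C(C)(C)C)cc1 | intermediate
4 | ethyl (2S,3S)-3-[4-(pivaloyloxy)phenyl]oxirane-2-carboxylate (cis) | CCOC(=O)[C@@H]1[C@H](c2ccc(OC(=O)C(C)(C)C)cc2)O1 | intermediate
5 | [(2R,3S)-3-[4-(pivaloyloxy)phenyl]oxiran-2-yl]methanol (cis) | OC[C@@H]1[C@H](c2ccc(OC(=O)C(C)(C)C)cc2)O1 | intermediate
6 | (2S,3S)-3-[4-(pivaloyloxy)phenyl]oxirane-2-carbaldehyde (cis) | O=C[C@@H]1[C@H](c2ccc(OC(=O)C(C)(C)C)cc2)O1 | intermediate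
7 | 2,3-dihydroxybenzaldehyde | O=Cc1cccc(O)c1O | starting material
8 | 2,3-bis(allyloxy)benzaldehyde | O=Cc1cccc(OCC=C)c1OCC=C | intermediate
9 | 2,3-bis(allyloxy)phenyl formate (not isolated) | O=COc1cccc(OCC=C)c1OCC=C | intermediate
10 | 2,3-bis(allyloxy)phenol | Oc1cccc(OCC=C)c1OCC=C | intermediate
11 | 4-[(2S,3R)-3-{(R)-[3,4-bis(allyloxy)-2-hydroxyphenyl](hydroxy)methyl}oxiran-2-yl]phenyl pivalate (cis-oxirane; formed as its titanium alkoxide, not isolated) | Oc1c(OCC=C)c(OCC=C)ccc1[C@@H](O)[C@H]1O[C@H]1c1ccc(OC(=O)C(C)(C)C)cc1 | intermediate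
12 | 4-[(2R,3R,4R)-7,8-bis(allyloxy)-3,4-dihydroxychroman-2-yl]phenyl pivalate (diol A, 2,3-cis-3,4-cis) | CC(C)(C)C(=O)Oc1ccc([C@H]2Oc3c(ccc(OCC=C)c3OCC=C)[C@@H](O)[C@H]2O)cc1 | intermediate
13 | 4-[(E)-3-oxoprop-1-en-1-yl]phenyl pivalate | O=C/C=C/c1ccc(OC(=O)C(C)(C)C)cc1 | intermediate
14 | (2S,3R)-3-[4-(pivaloyloxy)phenyl]oxirane-2-carbaldehyde (trans) | O=C[C@@H]1[C@@H](c2ccc(OC(=O)C(C)(C)C)cc2)O1 | intermediate
15 | 4-[(2R,3R)-3-{(R)-[3,4-bis(allyloxy)-2-hydroxyphenyl](hydroxy)methyl}oxiran-2-yl]phenyl pivalate (trans-oxirane; formed as its titanium alkoxide, not isolated) | Oc1c(OCC=C)c(OCC=C)ccc1[C@@H](O)[C@H]1O[C@@H]1c1ccc(OC(=O)C(C)(C)C)cc1 | intermediate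
16 | 4-[(2S,3R,4R)-7,8-bis(allyloxy)-3,4-dihydroxychroman-2-yl]phenyl pivalate (diol B, 2,3-trans-3,4-cis) | O[C@@H]1c2ccc(OCC=C)c(OCC=C)c2O[C@@H](c2ccc(OC(=O)C(C)(C)C)cc2)[C@@H]1O | intermediate
17 | cyclic 3,4-thionocarbonate of 16 (cis-fused 1,3-dioxolane-2-thione, C2, C3 and C4 as in 16) | S=C1O[C@@H]2c3ccc(OCC=C)c(OCC=C)c3O[C@@H](c3ccc(OC(=O)C(C)(C)C)cc3)[C@@H]2O1 | intermediate
18 | 4-[(R)-7,8-bis(allyloxy)-2H-chromen-2-yl]phenyl pivalate (flav-3-ene, C2 as in 16) | C=CCOc1ccc2C=C[C@H](c3ccc(OC(=O)C(C)(C)C)cc3)Oc2c1OCC=C | intermediate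
19 | 3,4-epoxide of 18 with the oxirane oxygen anti to the C2 aryl group, flavan numbering (2S,3R,4R) (not isolated) | CC(C)(C)C(=O)Oc1ccc([C@@H]2Oc3c(OCC=C)c(OCC=C)ccc3[C@H]3O[C@@H]23)cc1 | intermediate
20 | cyclic 3,4-O-(4-nitrophenyl)boronate of 12 (not isolated) | CC(C)(C)C(=O)Oc1ccc([C@H]2Oc3c(ccc(OCC=C)c3OCC=C)[C@H]3OB(c4ccc(cc4)[N+](=O)[O-])O[C@@H]23)cc1 | intermediate
21 | ether dimer with the two 3-oxygens bridged by the (4-nitrophenyl)boranediyl group (not isolated) | CC(C)(C)C(=O)Oc1ccc([C@H]2Oc3c(ccc(OCC=C)c3OCC=C)[C@@H](O[C@@H]3c4ccc(OCC=C)c(OCC=C)c4O[C@@H](c4ccc(OC(=O)C(C)(C)C)cc4)[C@@H]3OB5c4ccc(cc4)[N+](=O)[O-])[C@H]2O5)cc1 | intermediate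
22 | 7,8,7',8'-tetra-O-allyl... hexa-O-allyl di-O-pivaloyl ether dimer: 4-[(2R,3R,4R)-7,8-bis(allyloxy)-4-{[(2S,3R,4R)-7,8-bis(allyloxy)-3-hydroxy-2-[4-(pivaloyloxy)phenyl]chroman-4-yl]oxy}-3-hydroxychroman-2-yl]phenyl pivalate | CC(C)(C)C(=O)Oc1ccc([C@H]2Oc3c(ccc(OCC=C)c3OCC=C)[C@@H](O[C@@H]3c4ccc(OCC=C)c(OCC=C)c4O[C@@H](c4ccc(OC(=O)C(C)(C)C)cc4)[C@@H]3O)[C@H]2O)cc1 | intermediate
23 | (2R,3R,4R)-2-(4-hydroxyphenyl)-4-{[(2S,3R,4R)-3,7,8-trihydroxy-2-(4-hydroxyphenyl)chroman-4-yl]oxy}chromane-3,7,8-triol | Oc1ccc([C@H]2Oc3c(ccc(O)c3O)[C@@H](O[C@@H]3c4ccc(O)c(O)c4O[C@@H](c4ccc(O)cc4)[C@@H]3O)[C@H]2O)cc1 | target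

Total step count: 15. Longest linear sequence: 8 steps (steps 1, 2, 3, 4, 5, 8, 14, 15; the branch through steps 1, 9, 10, 11, 12, 13, 14, 15 is equally long).

Steps most likely to fail

Step 8. The annulation may be diverted by 5-exo opening of the oxirane at C3, by ionisation at the benzylic oxirane carbon with loss of configuration at C2, or by poor facial selectivity in the aldehyde addition that sets C4. The fallback uses known chemistry, sets out from epoxy alcohol 5 and phenol 10 and comes back at 12 by reversing the order of bond formation. Ti(OiPr)4-mediated C3-selective opening of the 2,3-epoxy alcohol 5 by phenol 10, with inversion at the benzylic carbon, should give (2R,3R)-3-[2,3-bis(allyloxy)phenoxy]-3-[4-(pivaloyloxy)phenyl]propane-1,2-diol F1. Selective oxidation of its primary alcohol (TEMPO, PhI(OAc)2) should give (2S,3R)-3-[2,3-bis(allyloxy)phenoxy]-2-hydroxy-3-[4-(pivaloyloxy)phenyl]propanal F2. An intramolecular Friedel–Crafts hydroxyalkylation of the electron-rich aryl ether onto the aldehyde (MgBr2·OEt2, CH2Cl2) then closes C4a–C4 to 12, any C4 epimer being removed by chromatography.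

Step 14. The borate may deliver O3 instead of O4 of half A, the C4 cation may be captured on the face away from the borate (loss of cis control in half B), or the labile oxirane 19 may solvolyse or rearrange before coupling. The fallback uses chemistry known for ether-linked flavan-3,4-diol dimers, sets out from diol 16 (before steps 12 and 13) and diol 12 and comes back at 22. Acid-catalysed thiolysis of 16 with benzyl mercaptan should give the 4-benzylsulfanyl derivative of 16 (4-OH replaced by SBn, either C4 epimer serves) F3. Thiophilic activation with AgBF4 in THF at 0 °C in the presence of excess 12 lets the 4-OH of 12 capture the C4 cation of half B. Stereo- and regiocontrol are then lower, and the 3,4-trans epimer and any O3-linked isomer have to be separated from 22.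

Step 11. The same failure modes as in step 8 apply, and the benzylic titanium alkoxide may also collapse to an ortho-quinone methide. The fallback uses known chemistry, sets out from enal 13 and phenol 10 and comes back at 18, bypassing 16 and 17. Phenylboronic acid and propionic acid in hot toluene (ortho-hydroxyalkylation, dehydration to the ortho-quinone methide, oxa-6π electrocyclisation) should give racemic 4-[7,8-bis(allyloxy)-2H-chromen-2-yl]phenyl pivalate F4. Preparative chromatography on a chiral stationary phase then delivers 18 and its enantiomer, 4-[(S)-7,8-bis(allyloxy)-2H-chromen-2-yl]phenyl pivalate F5, which is discarded.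

Further compounds
F1 | step 8 | (2R,3R)-3-[2,3-bis(allyloxy)phenoxy]-3-[4-(pivaloyloxy)phenyl]propane-1,2-diol | OC[C@@H](O)[C@H](Oc1cccc(OCC=C)c1OCC=C)c1ccc(OC(=O)C(C)(C)C)cc1
F2 | step 8 | (2S,3R)-3-[2,3-bis(allyloxy)phenoxy]-2-hydroxy-3-[4-(pivaloyloxy)phenyl]propanal | O=C[C@@H](O)[C@H](Oc1cccc(OCC=C)c1OCC=C)c1ccc(OC(=O)C(C)(C)C)cc1
F3 | step 14 | 4-benzylsulfanyl derivative of 16 (C4 epimer mixture, C2 and C3 as in 16) | c1ccccc1CSC1c2ccc(OCC=C)c(OCC=C)c2O[C@@H](c2ccc(OC(=O)C(C)(C)C)cc2)[C@@H]1O
F4 | step 11 | racemic 4-[7,8-bis(allyloxy)-2H-chromen-2-yl]phenyl pivalate | C=CCOc1ccc2C=CC(c3ccc(OC(=O)C(C)(C)C)cc3)Oc2c1OCC=C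
F5 | step 11 | 4-[(S)-7,8-bis(allyloxy)-2H-chromen-2-yl]phenyl pivalate | C=CCOc1ccc2C=C[C@@H](c3ccc(OC(=O)C(C)(C)C)cc3)Oc2c1OCC=C
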